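The route rests on reading the vicinal pair C4a–C4 / C3–OH of the pyran C ring (O1–C2–C3–C4–C4a–C8a) as the retron of a 1,2-aryl shift. The precursor is a cis-2-aryl-3-(mesyloxymethyl)-2,3-dihydrobenzofuran. In it C4 still hangs outside a five-membered ring and the A-ring carbon C4a is bound to C3. On ionisation the π-rich phloroglucinol A ring bridges to a phenonium ion, which water opens at C3. One operation enlarges the ring to the pyran, draws C4 into it and sets the C3 carbinol by inversion, cis to the C2 aryl group. Both stereocentres of the precursor come from an enantioselective, cis-selective Rh(II) C–H insertion. The 7-O-galloyl group is installed before the rearrangement.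

Key step: step 9

Numbering: chromans carry flavan numbering and compounds 7–14 carry benzofuran numbering. C3a, O on C4 and O on C6 of the benzofurans become C4a, O5 and O7 of the flavan.

Assumption: 3 and 9 are taken as catalogue compounds. The sense of induction of the Rh(II) tert-leucinate catalyst is assigned by analogy with simpler 2-(benzyloxy)phenyl diazoacetates, and the antipodal catalyst is equally accessible if the sense proves opposite.

Step 1
Reactants: 1 2',4',6'-trihydroxyacetophenone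
Product: 2 1-[2,6-dihydroxy-4-(triisopropylsilyloxy)phenyl]ethanone
Conditions: TIPSCl (1.05 equiv), imidazole, DMF, 0 °C
Reagents that add atoms: triisopropylsilyl chloride, CC(C)[Si](Cl)(C(C)C)C(C)C
Why: The two ortho hydroxyls are chelated to and flanked by the acetyl group, so the bulky silyl chloride should react only at the free para hydroxyl (the future O7) in a standard imidazole-promoted O-silylation.

Step 2
Reactants: 2 1-[2,6-dihydroxy-4-(triisopropylsilyloxy)phenyl]ethanone; 3 3,4,5-tris(benzyloxy)benzyl alcohol (2.3 equiv)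
Product: 4 1-[2,6-bis{[3,4,5-tris(benzyloxy)benzyl]oxy}-4-(triisopropylsilyloxy)phenyl]ethanone
Conditions: PPh3, DIAD, THF, 0 °C to rt
Reagents that add atoms: none
Why: Double Mitsunobu etherification alkylates both phenols under neutral conditions that spare the aryl silyl ether, and of the two identical benzylic ethers one is the future C2–aryl unit and the other the hydrogenolysable O5 protecting group.

Step 3
Reactants: 4 1-[2,6-bis{[3,4,5-tris(benzyloxy)benzyl]oxy}-4-(triisopropylsilyloxy)phenyl]ethanone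
Product: 5 methyl 2-[2,6-bis{[3,4,5-tris(benzyloxy)benzyl]oxy}-4-(triisopropylsilyloxy)phenyl]acetate
Conditions: Tl(NO3)3·3H2O, MeOH–HC(OMe)3 (1:1), 0 °C to rt
Reagents that add atoms: methanol, CO
Why: In this thallium(III)-mediated oxidative rearrangement of an aryl methyl ketone, oxythallation of the derived enol ether is followed by 1,2-migration of the very electron-rich aryl group with loss of Tl(I), and benzyl and TIPS ethers should tolerate the brief, mildly acidic treatment.

Step 4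
Reactants: 5 methyl 2-[2,6-bis{[3,4,5-tris(benzyloxy)benzyl]oxy}-4-(triisopropylsilyloxy)phenyl]acetate
Product: 6 methyl 2-diazo-2-[2,6-bis{[3,4,5-tris(benzyloxy)benzyl]oxy}-4-(triisopropylsilyloxy)phenyl]acetate
Conditions: p-ABSA, DBU, MeCN, 0 °C to rt
Reagents that add atoms: 4-acetamidobenzenesulfonyl azide, CC(=O)Nc1ccc(cc1)S(=O)(=O)N=[N+]=[N-]
Why: Regitz diazo transfer to the benzylic ester enolate gives the donor/acceptor diazoester, and none of the ethers is affected by DBU.

Step 5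
Reactants: 6 methyl 2-diazo-2-[2,6-bis{[3,4,5-tris(benzyloxy)benzyl]oxy}-4-(triisopropylsilyloxy)phenyl]acetate
Product: 7 methyl (2S,3R)-2-[3,4,5-tris(benzyloxy)phenyl]-4-{[3,4,5-tris(benzyloxy)benzyl]oxy}-6-(triisopropylsilyloxy)-2,3-dihydrobenzofuran-3-carboxylate (2,3-cis)
Conditions: Rh2(R-PTTL)4 (dirhodium tetrakis[N-phthaloyl-(R)-tert-leucinate], cat.), toluene, −60 °C
Reagents that add atoms: none
Why: Intramolecular 1,5 C–H insertion of the rhodium donor/acceptor carbenoid into the activated benzylic ether C–H of either of the two equivalent OCH2Ar groups forms the C2–C3 bond, and the chiral carboxylate ligands control both the absolute configuration and the kinetic cis relation of C2 and C3.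

Step 6
Reactants: 7 methyl (2S,3R)-cis-dihydrobenzofuran-3-carboxylate
Product: 8 [(2S,3S)-2-[3,4,5-tris(benzyloxy)phenyl]-4-{[3,4,5-tris(benzyloxy)benzyl]oxy}-6-(triisopropylsilyloxy)-2,3-dihydrobenzofuran-3-yl]methanol (2,3-cis)
Conditions: DIBAL-H (3 equiv), CH2Cl2, −78 °C to −20 °C; aq. potassium sodium tartrate
Reagents that add atoms: none
Why: Low-temperature hydride reduction of the ester outruns enolisation, so the epimerisable cis C3 centre is retained and the silyl and benzyl ethers are untouched.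

Step 7
Reactants: 9 3,4,5-tris(benzyloxy)benzoic acid
Product: 10 3,4,5-tris(benzyloxy)benzoyl chloride
Conditions: (COCl)2, DMF (cat.), CH2Cl2, 0 °C to rt
Reagents that add atoms: oxalyl chloride, ClC(=O)C(=O)Cl
Why: This is the standard DMF-catalysed conversion of a carboxylic acid into its chloride, which is compatible with benzyl ethers.

Step 8
Reactants: 8 cis-(2S,3S)-dihydrobenzofuran-3-ylmethanol; 10 3,4,5-tris(benzyloxy)benzoyl chloride
Product: 12 (2S,3S)-3-(hydroxymethyl)-2-[3,4,5-tris(benzyloxy)phenyl]-4-{[3,4,5-tris(benzyloxy)benzyl]oxy}-2,3-dihydrobenzofuran-6-yl 3,4,5-tris(benzyloxy)benzoate, via phenol 11 (not isolated)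
Conditions: TBAF (1.0 equiv), THF, −20 °C; then 10 (1.05 equiv), −20 °C to 0 °C
Reagents that add atoms: none
Why: Fluoride cleaves only the aryl Si–O bond, and the tetrabutylammonium phenoxide so formed is acylated much faster than the neutral primary alcohol, which places the galloyl unit on the future O7 without further protection.

Step 9
Reactants: 12 (2S,3S)-3-(hydroxymethyl)-2,3-dihydrobenzofuran-6-yl gallate
Product: 15 (2R,3R)-3-hydroxy-2-[3,4,5-tris(benzyloxy)phenyl]-5-{[3,4,5-tris(benzyloxy)benzyl]oxy}chroman-7-yl 3,4,5-tris(benzyloxy)benzoate, via mesylate 13 (not isolated), via phenonium mesylate 14 (not isolated)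
Conditions: MsCl, Et3N, CH2Cl2, −20 °C; solvent exchange; (CF3)2CHOH–H2O (9:1), 2,6-lutidine, 40 °C
Reagents that add atoms: methanesulfonyl chloride, CS(=O)(=O)Cl (mesyl group of 13 and 14 only); water, O (hydroxyl oxygen on C3 of 15)
Why: Mesylation activates the primary alcohol, and in the strongly ionising, weakly nucleophilic medium the A-ring ipso carbon C3a (future C4a), pushed by the ortho oxygens O1 and O on C4, displaces mesylate from the exocyclic CH2 (Ar1-3 participation) to give the spirocyclopropyl arenium (phenonium) ion 14; water then attacks the ring-fusion carbon C3 and breaks the C3–C3a bond, so that the aryl carbon ends on the former exocyclic carbon (now C4) and the ring O1–C2–C3–C3a–C7a grows by one atom to the pyran ring. The closest known reaction type is the Wagner–Meerwein 1,2-aryl shift in the solvolysis of β-aryl sulfonates, in its ring-enlarging form known for benzocycloalkenylmethyl sulfonates and for the ring-expanding solvolysis of indoline-fused spirocyclopropylcyclohexadienones to 3-substituted tetrahydroquinolines. The only ring that is closed is the transient cyclopropane (3-exo-tet); the pyran ring is not closed by cyclisation but results from scission of the bond shared by the three- and five-membered rings of 14. The one new stereocentre, the C3 carbinol, is controlled by the C3 centre of 12, because water must enter anti to the departing aryl carbon (inversion), which translates the cis CH2OMs/aryl relation into the cis OH/aryl relation (2R,3R), while C2 is not involved. The step needs aryl rather than hydride migration and opening at the secondary C3 rather than at the primary CH2: the first is secured by the two alkoxy donors ortho to C3a, the second by the larger share of positive charge on the more substituted cyclopropane carbon (helped by the 6-acyloxy group, which makes the ion less stabilised and its opening looser) and by release of the strain of the cis-2,3-disubstituted five-membered ring. Addition of water at CH2 would only return alcohol 12, which can be resubmitted.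

Step 10
Reactants: 15 (2R,3R)-perbenzylated epigallocatechin 7-O-gallate
Product: 16 epigallocatechin 7-O-gallate, (2R,3R)-3,5-dihydroxy-2-(3,4,5-trihydroxyphenyl)chroman-7-yl 3,4,5-trihydroxybenzoate
Conditions: H2 (1 atm), Pd(OH)2/C, THF–MeOH (1:1), rt, exclusion of air on work-up
Reagents that add atoms: none
Why: Catalytic hydrogenolysis removes the nine benzyl ethers and the 3,4,5-tris(benzyloxy)benzyl ether on O5 under neutral conditions that leave the aryl ester, the endocyclic C2–O1 bond and both stereocentres intact, as is usual for perbenzylated flavan-3-ol gallates.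

Compound list
1 | 2',4',6'-trihydroxyacetophenone | CC(=O)c1c(O)cc(O)cc1O | starting material
2 | 1-[2,6-dihydroxy-4-(triisopropylsilyloxy)phenyl]ethanone | CC(=O)c1c(O)cc(O[Si](C(C)C)(C(C)C)C(C)C)cc1O | intermediate
3 | 3,4,5-tris(benzyloxy)benzyl alcohol | OCc1cc(OCc2ccccc2)c(OCc2ccccc2)c(OCc2ccccc2)c1 | starting material
4 | 1-[2,6-bis{[3,4,5-tris(benzyloxy)benzyl]oxy}-4-(triisopropylsilyloxy)phenyl]ethanone | CC(=O)c1c(OCc3cc(OCc4ccccc4)c(OCc4ccccc4)c(OCc4ccccc4)c3)cc(O[Si](C(C)C)(C(C)C)C(C)C)cc1OCc3cc(OCc4ccccc4)c(OCc4ccccc4)c(OCc4ccccc4)c3 | intermediate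
5 | methyl 2-[2,6-bis{[3,4,5-tris(benzyloxy)benzyl]oxy}-4-(triisopropylsilyloxy)phenyl]acetate | COC(=O)Cc1c(OCc3cc(OCc4ccccc4)c(OCc4ccccc4)c(OCc4ccccc4)c3)cc(O[Si](C(C)C)(C(C)C)C(C)C)cc1OCc3cc(OCc4ccccc4)c(OCc4ccccc4)c(OCc4ccccc4)c3 | intermediate
6 | methyl 2-diazo-2-[2,6-bis{[3,4,5-tris(benzyloxy)benzyl]oxy}-4-(triisopropylsilyloxy)phenyl]acetate | COC(=O)C(=[N+]=[N-])c1c(OCc3cc(OCc4ccccc4)c(OCc4ccccc4)c(OCc4ccccc4)c3)cc(O[Si](C(C)C)(C(C)C)C(C)C)cc1OCc3cc(OCc4ccccc4)c(OCc4ccccc4)c(OCc4ccccc4)c3 | intermediate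
7 | methyl (2S,3R)-2-[3,4,5-tris(benzyloxy)phenyl]-4-{[3,4,5-tris(benzyloxy)benzyl]oxy}-6-(triisopropylsilyloxy)-2,3-dihydrobenzofuran-3-carboxylate (cis) | CC(C)[Si](Oc1cc(OCc3cc(OCc4ccccc4)c(OCc4ccccc4)c(OCc4ccccc4)c3)c2c(c1)O[C@H](c3cc(OCc4ccccc4)c(OCc4ccccc4)c(OCc4ccccc4)c3)[C@@H]2C(=O)OC)(C(C)C)C(C)C | intermediate
8 | [(2S,3S)-2-[3,4,5-tris(benzyloxy)phenyl]-4-{[3,4,5-tris(benzyloxy)benzyl]oxy}-6-(triisopropylsilyloxy)-2,3-dihydrobenzofuran-3-yl]methanol (cis) | CC(C)[Si](Oc1cc(OCc3cc(OCc4ccccc4)c(OCc4ccccc4)c(OCc4ccccc4)c3)c2c(c1)O[C@H](c3cc(OCc4ccccc4)c(OCc4ccccc4)c(OCc4ccccc4)c3)[C@@H]2CO)(C(C)C)C(C)C | intermediate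
9 | 3,4,5-tris(benzyloxy)benzoic acid | OC(=O)c1cc(OCc2ccccc2)c(OCc2ccccc2)c(OCc2ccccc2)c1 | starting material
10 | 3,4,5-tris(benzyloxy)benzoyl chloride | ClC(=O)c1cc(OCc2ccccc2)c(OCc2ccccc2)c(OCc2ccccc2)c1 | intermediate
11 | (2S,3S)-3-(hydroxymethyl)-2-[3,4,5-tris(benzyloxy)phenyl]-4-{[3,4,5-tris(benzyloxy)benzyl]oxy}-2,3-dihydrobenzofuran-6-ol (formed as its tetrabutylammonium phenoxide, not isolated) | Oc1cc(OCc3cc(OCc4ccccc4)c(OCc4ccccc4)c(OCc4ccccc4)c3)c2c(c1)O[C@H](c3cc(OCc4ccccc4)c(OCc4ccccc4)c(OCc4ccccc4)c3)[C@@H]2CO | intermediate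
12 | (2S,3S)-3-(hydroxymethyl)-2-[3,4,5-tris(benzyloxy)phenyl]-4-{[3,4,5-tris(benzyloxy)benzyl]oxy}-2,3-dihydrobenzofuran-6-yl 3,4,5-tris(benzyloxy)benzoate | O=C(Oc1cc(OCc3cc(OCc4ccccc4)c(OCc4ccccc4)c(OCc4ccccc4)c3)c2c(c1)O[C@H](c3cc(OCc4ccccc4)c(OCc4ccccc4)c(OCc4ccccc4)c3)[C@@H]2CO)c3cc(OCc4ccccc4)c(OCc4ccccc4)c(OCc4ccccc4)c3 | intermediate
13 | (2S,3S)-3-(mesyloxymethyl) analogue of 12 (not isolated) | O=C(Oc1cc(OCc3cc(OCc4ccccc4)c(OCc4ccccc4)c(OCc4ccccc4)c3)c2c(c1)O[C@H](c3cc(OCc4ccccc4)c(OCc4ccccc4)c(OCc4ccccc4)c3)[C@@H]2COS(C)(=O)=O)c3cc(OCc4ccccc4)c(OCc4ccccc4)c(OCc4ccccc4)c3 | intermediate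
14 | phenonium (spirocyclopropyl arenium) ion drawn as its O1-oxocarbenium form, mesylate salt (not isolated) | O=C(OC1=CC2=[O+][C@H](c3cc(OCc4ccccc4)c(OCc4ccccc4)c(OCc4ccccc4)c3)[C@@H]5C[C@]25C(OCc3cc(OCc4ccccc4)c(OCc4ccccc4)c(OCc4ccccc4)c3)=C1)c3cc(OCc4ccccc4)c(OCc4ccccc4)c(OCc4ccccc4)c3.CS(=O)(=O)[O-] | intermediate
15 | (2R,3R)-3-hydroxy-2-[3,4,5-tris(benzyloxy)phenyl]-5-{[3,4,5-tris(benzyloxy)benzyl]oxy}chroman-7-yl 3,4,5-tris(benzyloxy)benzoate (2,3-cis) | O=C(Oc1cc(OCc3cc(OCc4ccccc4)c(OCc4ccccc4)c(OCc4ccccc4)c3)c2c(c1)O[C@H](c3cc(OCc4ccccc4)c(OCc4ccccc4)c(OCc4ccccc4)c3)[C@H](O)C2)c3cc(OCc4ccccc4)c(OCc4ccccc4)c(OCc4ccccc4)c3 | intermediate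
16 | epigallocatechin 7-O-gallate, (2R,3R) | O=C(Oc1cc(O)c2c(c1)O[C@H](c1cc(O)c(O)c(O)c1)[C@H](O)C2)c1cc(O)c(O)c(O)c1 | target

Total step count: 10. Longest linear sequence: 9 steps (steps 1–6 and 8–10, from 1 to 16).

Steps most likely to fail

Step 9. Three processes could defeat the step:
- Water may add to the less hindered exocyclic carbon of the bridged ion, so that the ring does not grow.
- The C3 hydride may migrate instead of the aryl carbon, followed by proton loss from C2 and aromatisation of the five-membered ring.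
- The constrained geometry of the fused five-membered ring may slow aryl bridging.

The fallback sets out from 7 and comes back at 15. It keeps the same ring enlargement but lets an oxygen on C3 drive it.
- Enolisation of 7 with KHMDS and hydroxylation with 2-(phenylsulfonyl)-3-phenyloxaziridine (THF, −78 °C, attack anti to the C2 aryl group) should give the α-hydroxy ester F1. The configuration of this centre is of no consequence.
- LiAlH4 reduction should give the diol F2.
- MsCl/collidine at low temperature should mesylate only the primary hydroxyl and give the monomesylate F3.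
- Semipinacol rearrangement (Et2AlCl, CH2Cl2, −78 °C to 0 °C) moves the same aryl carbon from C3 to CH2 with formation of the carbonyl group, so the regiochemistry is unambiguous. It should give the (2R)-flavan-3-one F4.
- L-Selectride (THF, −78 °C) delivers hydride anti to the C2 aryl group and should give the cis alcohol F5.
- TBAF followed by 10, via the phenol F6, should acylate the phenoxide in preference to the hindered secondary alcohol and give 15.

Step 5. The di-ortho-substituted, very electron-rich aryl group may twist out of conjugation with the carbenoid. This would erode facial and cis selectivity and allow carbene dimerisation to compete.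

The fallback sets out from 6 and comes back at 7. Stereocontrol is moved from catalysis to resolution. Decomposition of 6 with achiral Rh2(OAc)4 in CH2Cl2 should give the racemic cis ester, that is 7 together with its mirror image, the (2R,3S) ester F7. Preparative supercritical-fluid chromatography on a polysaccharide-based chiral stationary phase then delivers 7.

Step 3. Enol ether formation at the ketone flanked by two bulky ortho substituents may be slow. Ring thallation or oxidation of the electron-rich arenes and acid-induced loss of the benzylic ethers could then take over.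

The fallback sets out from 4 and comes back at 6, bypassing 5.
- SeO2 in pyridine (90 °C) should oxidise the methyl ketone to the arylglyoxylic acid F8.
- TMSCHN2 should give the methyl arylglyoxylate F9.
- Condensation with tosylhydrazide should give the tosylhydrazone F10.
- DBU in CH2Cl2 then eliminates sulfinate (Bamford–Stevens type) to give diazoester 6 directly.

Further compounds
F1 | step 9 | methyl (2R,3S)-3-hydroxy-2-[3,4,5-tris(benzyloxy)phenyl]-4-{[3,4,5-tris(benzyloxy)benzyl]oxy}-6-(triisopropylsilyloxy)-2,3-dihydrobenzofuran-3-carboxylate | CC(C)[Si](Oc1cc(OCc3cc(OCc4ccccc4)c(OCc4ccccc4)c(OCc4ccccc4)c3)c2c(c1)O[C@H](c3cc(OCc4ccccc4)c(OCc4ccccc4)c(OCc4ccccc4)c3)[C@]2(O)C(=O)OC)(C(C)C)C(C)C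
F2 | step 9 | (2R,3R)-3-(hydroxymethyl)-2-[3,4,5-tris(benzyloxy)phenyl]-4-{[3,4,5-tris(benzyloxy)benzyl]oxy}-6-(triisopropylsilyloxy)-2,3-dihydrobenzofuran-3-ol | CC(C)[Si](Oc1cc(OCc3cc(OCc4ccccc4)c(OCc4ccccc4)c(OCc4ccccc4)c3)c2c(c1)O[C@H](c3cc(OCc4ccccc4)c(OCc4ccccc4)c(OCc4ccccc4)c3)[C@]2(O)CO)(C(C)C)C(C)C
F3 | step 9 | primary monomesylate of F2, (2R,3R) | CC(C)[Si](Oc1cc(OCc3cc(OCc4ccccc4)c(OCc4ccccc4)c(OCc4ccccc4)c3)c2c(c1)O[C@H](c3cc(OCc4ccccc4)c(OCc4ccccc4)c(OCc4ccccc4)c3)[C@]2(O)COS(C)(=O)=O)(C(C)C)C(C)C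
F4 | step 9 | (2R)-2-[3,4,5-tris(benzyloxy)phenyl]-5-{[3,4,5-tris(benzyloxy)benzyl]oxy}-7-(triisopropylsilyloxy)chroman-3-one | CC(C)[Si](Oc1cc(OCc3cc(OCc4ccccc4)c(OCc4ccccc4)c(OCc4ccccc4)c3)c2c(c1)O[C@H](c3cc(OCc4ccccc4)c(OCc4ccccc4)c(OCc4ccccc4)c3)C(=O)C2)(C(C)C)C(C)C
F5 | step 9 | (2R,3R)-2-[3,4,5-tris(benzyloxy)phenyl]-5-{[3,4,5-tris(benzyloxy)benzyl]oxy}-7-(triisopropylsilyloxy)chroman-3-ol | CC(C)[Si](Oc1cc(OCc3cc(OCc4ccccc4)c(OCc4ccccc4)c(OCc4ccccc4)c3)c2c(c1)O[C@H](c3cc(OCc4ccccc4)c(OCc4ccccc4)c(OCc4ccccc4)c3)[C@H](O)C2)(C(C)C)C(C)C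
F6 | step 9 | (2R,3R)-2-[3,4,5-tris(benzyloxy)phenyl]-5-{[3,4,5-tris(benzyloxy)benzyl]oxy}chroman-3,7-diol | Oc1cc(OCc3cc(OCc4ccccc4)c(OCc4ccccc4)c(OCc4ccccc4)c3)c2c(c1)O[C@H](c3cc(OCc4ccccc4)c(OCc4ccccc4)c(OCc4ccccc4)c3)[C@H](O)C2
F7 | step 5 | methyl (2R,3S)-2-[3,4,5-tris(benzyloxy)phenyl]-4-{[3,4,5-tris(benzyloxy)benzyl]oxy}-6-(triisopropylsilyloxy)-2,3-dihydrobenzofuran-3-carboxylate (mirror image of 7) | CC(C)[Si](Oc1cc(OCc3cc(OCc4ccccc4)c(OCc4ccccc4)c(OCc4ccccc4)c3)c2c(c1)O[C@@H](c3cc(OCc4ccccc4)c(OCc4ccccc4)c(OCc4ccccc4)c3)[C@H]2C(=O)OC)(C(C)C)C(C)C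
F8 | step 3 | 2-oxo-2-[2,6-bis{[3,4,5-tris(benzyloxy)benzyl]oxy}-4-(triisopropylsilyloxy)phenyl]acetic acid | OC(=O)C(=O)c1c(OCc3cc(OCc4ccccc4)c(OCc4ccccc4)c(OCc4ccccc4)c3)cc(O[Si](C(C)C)(C(C)C)C(C)C)cc1OCc3cc(OCc4ccccc4)c(OCc4ccccc4)c(OCc4ccccc4)c3
F9 | step 3 | methyl 2-oxo-2-[2,6-bis{[3,4,5-tris(benzyloxy)benzyl]oxy}-4-(triisopropylsilyloxy)phenyl]acetate | COC(=O)C(=O)c1c(OCc3cc(OCc4ccccc4)c(OCc4ccccc4)c(OCc4ccccc4)c3)cc(O[Si](C(C)C)(C(C)C)C(C)C)cc1OCc3cc(OCc4ccccc4)c(OCc4ccccc4)c(OCc4ccccc4)c3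
F10 | step 3 | tosylhydrazone of F9 | COC(=O)C(=NNS(=O)(=O)c5ccc(C)cc5)c1c(OCc3cc(OCc4ccccc4)c(OCc4ccccc4)c(OCc4ccccc4)c3)cc(O[Si](C(C)C)(C(C)C)C(C)C)cc1OCc3cc(OCc4ccccc4)c(OCc4ccccc4)c(OCc4ccccc4)c3
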